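**Retrosynthetic overview**
1. Last step: intramolecular Nozaki–Hiyama–Kishi allylation forms C6–C7 from an acyclic 2-(bromomethyl)enoate / Z-enal. The ten-membered carbocycle closes first and the γ-lactone closes onto it in the same flask; both ester side chains are already in place.
2. The C11–C13 acrylate unit comes from the C7 aldehyde (vinylalumination, then SN2' bromination). C3–C4 comes from a B-alkyl Suzuki coupling with (Z)-3-iodobut-2-en-1-ol, which fixes the 4Z olefin.
3. The acyclic C2–C1=C10(CO2Me)–C9(O)–C8(O)–C7 core comes from unsymmetrical ozonolysis of the 3,4-alkene of a methyl (5S,6R)-5,6-diacyloxycyclohexa-1,3-diene-1-carboxylate. The six-membered ring is cut open; its cis-diol becomes C8/C9 and its ring-cis enoate becomes the 1(10) olefin.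
4. That diene diol comes from methyl benzoate by enzymatic dearomatising cis-dihydroxylation (key step: C8, C9 and the enoate geometry are set in one operation).
5. The C8 acyl group comes from tiglyl alcohol (Sharpless epoxidation, oxidation, C3-selective acetolysis).

Assumption: the whole-cell toluene dioxygenase catalyst E. coli JM109 (pDTG601A) is at hand as a standard biocatalyst.
Notation: AHMB = (2S,3S)-3-acetoxy-2-hydroxy-2-methylbutanoyl; atom labels C1–C14 in the explanations follow germacrane numbering of the target (C6 lactone carbinol, C7 ring fusion, C8/C9 ester carbons, C10 bearing CO2Me).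

**Route**

Step 1
Reactants: 1 methyl benzoate
Product: 2 methyl (5S,6R)-5,6-dihydroxycyclohexa-1,3-diene-1-carboxylate
Conditions: E. coli JM109 (pDTG601A) whole cells (toluene dioxygenase), glucose-fed fermentation, air, pH 6.8, 37 → 30 °C; EtOAc extraction
Reagents that add atoms: dioxygen, O=O
Why: Toluene-dioxygenase arene cis-dihydroxylation adds O2 suprafacially across C2–C3 of the benzoate, breaking aromaticity and setting both carbinol centres in the known (5S,6R) sense (future C8 S and C9 R), while the surviving ester-bearing ring alkene is the future 1(10) olefin with its ring-cis geometry.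

Step 2
Reactants: 3 (E)-2-methylbut-2-en-1-ol (tiglyl alcohol)
Product: 4 [(2R,3R)-2,3-dimethyloxiran-2-yl]methanol
Conditions: Ti(OiPr)4 (5 mol%), D-(−)-diisopropyl tartrate (6 mol%), tBuOOH, 4 Å molecular sieves, CH2Cl2, −20 °C
Reagents that add atoms: tert-butyl hydroperoxide, CC(C)(C)OO
Why: Sharpless asymmetric epoxidation; the titanium D-(−)-tartrate catalyst delivers the peroxide oxygen to the allylic alcohol face that gives the (2R,3R)-epoxide, fixing both future side-chain centres.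

Step 3
Reactants: 4 [(2R,3R)-2,3-dimethyloxiran-2-yl]methanol
Product: 5 (2S,3R)-2,3-dimethyloxirane-2-carboxylic acid
Conditions: RuCl3·xH2O (2 mol%), NaIO4, CCl4/MeCN/H2O, rt
Reagents that add atoms: water, O; sodium periodate NaIO4, [Na+].[O-]I(=O)(=O)=O
Why: RuO4 oxidation (catalytic RuCl3, periodate as terminal oxidant) takes the primary alcohol to the acid through the aldehyde hydrate without touching the epoxide; no stereocentre changes (the C2 label switches only because CO2H outranks C3).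

Step 4
Reactants: 5 (2S,3R)-2,3-dimethyloxirane-2-carboxylic acid
Product: 6 (2S,3S)-3-acetoxy-2-hydroxy-2-methylbutanoic acid (AHMB-OH)
Conditions: AcOH (5 equiv), Ti(OiPr)4 (1.5 equiv), CH2Cl2, rt; aq. tartaric acid work-up
Reagents that add atoms: acetic acid, CC(=O)O
Why: Titanium-chelate-assisted SN2 opening of a 2,3-epoxy acid; acetate attacks C3 (C2 is quaternary and α to the carboxyl) with inversion and C2 is untouched, giving the (2S,3S) acid.

Step 5
Reactants: 2 methyl (5S,6R)-5,6-dihydroxycyclohexa-1,3-diene-1-carboxylate; 6 (2S,3S)-3-acetoxy-2-hydroxy-2-methylbutanoic acid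
Product: 7 methyl (5S,6R)-5-(AHMB-oxy)-6-hydroxycyclohexa-1,3-diene-1-carboxylate
Conditions: 2-methyl-6-nitrobenzoic anhydride, Et3N, DMAP (cat.), CH2Cl2, 0 °C → rt
Reagents that add atoms: none
Why: Shiina esterification; the hindered acyl donor should react only at the distal C5 hydroxyl (the C6 hydroxyl is flanked by the ester-bearing sp2 carbon and hydrogen-bonded to it), and the tertiary α-hydroxyl of 6 is too hindered to be acylated; no stereocentre is touched.

Step 6
Reactants: 7 methyl (5S,6R)-5-(AHMB-oxy)-6-hydroxycyclohexa-1,3-diene-1-carboxylate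
Product: 8 methyl (5S,6R)-5-(AHMB-oxy)-6-(isobutyryloxy)cyclohexa-1,3-diene-1-carboxylate
Conditions: iPrCOCl, pyridine, CH2Cl2, −20 → 0 °C
Reagents that add atoms: isobutyryl chloride, CC(C)C(Cl)=O
Why: Acylation of the remaining secondary allylic alcohol with an acid chloride under mild base; the tertiary alcohol does not react below 0 °C and the cold, short reaction avoids aromatising elimination.

Step 7
Reactants: 8 methyl (5S,6R)-5-(AHMB-oxy)-6-(isobutyryloxy)cyclohexa-1,3-diene-1-carboxylate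
Product: 11 methyl (2E)-2-[(1R,2R)-2-(AHMB-oxy)-1-(isobutyryloxy)-3,3-dimethoxypropyl]-4-oxobut-2-enoate, via aldehyde methoxy-hydroperoxide 9 (not isolated), via acetal methoxy-hydroperoxide 10 (not isolated)
Conditions: O3 (1 equiv, Sudan Red end-point), CH2Cl2/MeOH (5:1), −78 °C; TsOH·H2O (cat.), −78 °C → rt; NaHCO3; Me2S, rt
Reagents that add atoms: ozone, [O-][O+]=O; methanol, CO
Why: Unsymmetrical (Schreiber-type) ozonolysis; ozone takes the electron-richer γ,δ-alkene of the dienoate, Criegee fragmentation places the carbonyl oxide at C2 (away from the inductively withdrawing C8–O carbon) where methanol traps it, TsOH/MeOH acetalises the free C7 aldehyde, and Me2S then unveils the C2 enal with the enoate geometry inherited from the ring.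

Step 8
Reactants: 11 methyl (2E)-2-[(1R,2R)-2-(AHMB-oxy)-1-(isobutyryloxy)-3,3-dimethoxypropyl]-4-oxobut-2-enoate
Product: 12 methyl (2E)-2-[(1R,2R)-2-(AHMB-oxy)-1-(isobutyryloxy)-3,3-dimethoxypropyl]penta-2,4-dienoate
Conditions: Ph3PCH3Br, KN(SiMe3)2, THF, −78 → 0 °C
Reagents that add atoms: methyltriphenylphosphonium bromide, C[P+](c1ccccc1)(c1ccccc1)c1ccccc1.[Br-]
Why: Wittig methylenation; the ylide adds to the aldehyde at −78 °C far faster than it deprotonates or attacks the esters, acetal or tertiary alcohol, and the enoate geometry is untouched.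

Step 9
Reactants: 13 but-2-yn-1-ol
Product: 15 (Z)-3-iodobut-2-en-1-ol, via cyclic alkenylaluminate 14 (not isolated)
Conditions: NaAlH2(OCH2CH2OMe)2, THF, 0 °C → rt; I2, −78 °C → rt
Reagents that add atoms: iodine, II
Why: Hydroxyl-directed trans-hydroalumination of the propargylic alcohol places aluminium on C3 through a five-membered chelate, and iodinolysis with retention gives the Z vinyl iodide.

Step 10
Reactants: 12 methyl (2E)-2-[(1R,2R)-2-(AHMB-oxy)-1-(isobutyryloxy)-3,3-dimethoxypropyl]penta-2,4-dienoate; 15 (Z)-3-iodobut-2-en-1-ol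
Product: 17 methyl (2E,6Z)-2-[(1R,2R)-2-(AHMB-oxy)-1-(isobutyryloxy)-3,3-dimethoxypropyl]-8-hydroxy-6-methylocta-2,6-dienoate, via B-alkyl-9-BBN borane 16 (not isolated)
Conditions: 9-BBN, THF, 0 °C → rt; then 15 (1.3 equiv), Pd(dppf)Cl2·CH2Cl2 (5 mol%), AsPh3, aq. K3PO4, DMF, rt
Reagents that add atoms: none
Why: Hydroboration then B-alkyl Suzuki–Miyaura coupling; 9-BBN adds anti-Markovnikov to the terminal vinyl group only (the trisubstituted enoate alkene, esters and acetal are inert) and the primary alkylborane couples with the vinyl iodide with retention, fixing the 4Z olefin, while the excess of 15 keeps zerovalent palladium away from the allylic isobutyrate.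

Step 11
Reactants: 17 methyl (2E,6Z)-2-[(1R,2R)-2-(AHMB-oxy)-1-(isobutyryloxy)-3,3-dimethoxypropyl]-8-hydroxy-6-methylocta-2,6-dienoate
Product: 18 methyl (2E,6Z)-2-[(1R,2R)-2-(AHMB-oxy)-1-(isobutyryloxy)-3,3-dimethoxypropyl]-6-methyl-8-oxoocta-2,6-dienoate
Conditions: TEMPO (10 mol%), PhI(OAc)2, CH2Cl2, rt
Reagents that add atoms: none
Why: Oxoammonium (TEMPO) oxidation converts the primary allylic alcohol into the enal under neutral conditions without Z to E isomerisation; the tertiary alcohol and the acetal are inert.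

Step 12
Reactants: 18 methyl (2E,6Z)-2-[(1R,2R)-2-(AHMB-oxy)-1-(isobutyryloxy)-3,3-dimethoxypropyl]-6-methyl-8-oxoocta-2,6-dienoate
Product: 19 methyl (2E,6Z)-2-[(1R,2R)-2-(AHMB-oxy)-1-(isobutyryloxy)-3-oxopropyl]-6-methyl-8-oxoocta-2,6-dienoate
Conditions: TFA/H2O (9:1), CH2Cl2, 0 °C, 1 h
Reagents that add atoms: water, O
Why: Acid hydrolysis of the dimethyl acetal, helped by the neighbouring C8 ester carbonyl, frees the C7 aldehyde; the short cold exposure should be tolerated by the electron-poor Z-enal, the esters and the tertiary alcohol, and C8 does not enolise under acid.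

Step 13
Reactants: 19 methyl (2E,6Z)-2-[(1R,2R)-2-(AHMB-oxy)-1-(isobutyryloxy)-3-oxopropyl]-6-methyl-8-oxoocta-2,6-dienoate
Product: 20 methyl (2E,6Z)-2-[(1R,2S,3RS)-2-(AHMB-oxy)-3-hydroxy-1-(isobutyryloxy)-4-(methoxycarbonyl)pent-4-en-1-yl]-6-methyl-8-oxoocta-2,6-dienoate
Conditions: iBu2AlH, N-methylmorpholine N-oxide, THF, 0 °C; methyl propiolate, 0 °C; then 19, 0 °C → rt; dilute HCl work-up
Reagents that add atoms: methyl propiolate, C#CC(=O)OC
Why: Vinylalumination (a base-free Baylis–Hillman-type hydroxyalkylation); hydroalumination of methyl propiolate gives the α-(methoxycarbonyl)vinyl alane, which adds to the more electrophilic non-conjugated C7 aldehyde and not to the β,β-disubstituted enal, the absence of amine base avoids β-acyloxy elimination, and the new carbinol configuration is erased in step 14.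

Step 14
Reactants: 20 methyl (2E,6Z)-2-[(1R,2S,3RS)-2-(AHMB-oxy)-3-hydroxy-1-(isobutyryloxy)-4-(methoxycarbonyl)pent-4-en-1-yl]-6-methyl-8-oxoocta-2,6-dienoate
Product: 21 methyl (2E,6Z)-2-[(1R,2S,3Z)-2-(AHMB-oxy)-4-(bromomethyl)-1-(isobutyryloxy)-5-methoxy-5-oxopent-3-en-1-yl]-6-methyl-8-oxoocta-2,6-dienoate
Conditions: NBS, Me2S, CH2Cl2, 0 °C → rt
Reagents that add atoms: N-bromosuccinimide, O=C1CCC(=O)N1Br
Why: Corey–Kim-type activation of the allylic alcohol followed by SN2' attack of bromide gives the thermodynamic (Z)-2-(bromomethyl)enoate and removes the C7 carbinol; the tertiary alcohol has no substitution pathway and the enal is untouched.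

Step 15
Reactants: 21 methyl (2E,6Z)-2-[(1R,2S,3Z)-2-(AHMB-oxy)-4-(bromomethyl)-1-(isobutyryloxy)-5-methoxy-5-oxopent-3-en-1-yl]-6-methyl-8-oxoocta-2,6-dienoate
Product: 23 CNP0479879.1, methyl (3aS,4S,5R,6E,10Z,11aR)-4-(AHMB-oxy)-5-(isobutyryloxy)-10-methyl-3-methylidene-2-oxo-2,3,3a,4,5,8,9,11a-octahydrocyclodeca[b]furan-6-carboxylate, via cyclodecadienyl hydroxy ester 22 (not isolated)
Conditions: CrCl2 (8 equiv), THF, 3 mM (syringe-pump addition), rt; aq. NH4Cl; PPTS (cat.), CH2Cl2, rt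
Reagents that add atoms: none
Why: Intramolecular Nozaki–Hiyama–Kishi (Barbier-type) allylation; the allylchromium adds through its γ-carbon C7 to the C6 aldehyde and closes the ten-membered ring, the ring tether is expected to enforce the anti adduct (trans-lactone) while allylic 1,3-strain at C8 (C8–H in the enoate plane, ring carbon C9 opposite the incoming aldehyde) puts C11 cis to the C8 ester, and the alkoxide then lactonises onto the acrylate ester.

**Compound list**
1 | methyl benzoate | COC(=O)c1ccccc1 | starting material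
2 | methyl (5S,6R)-5,6-dihydroxycyclohexa-1,3-diene-1-carboxylate | C1=C(C(=O)OC)[C@@H](O)[C@@H](O)C=C1 | intermediate
3 | (E)-2-methylbut-2-en-1-ol | C/C=C(\C)CO | starting material
4 | [(2R,3R)-2,3-dimethyloxiran-2-yl]methanol | OC[C@@]1(C)O[C@@H]1C | intermediate
5 | (2S,3R)-2,3-dimethyloxirane-2-carboxylic acid | OC(=O)[C@@]1(C)O[C@@H]1C | intermediate
6 | (2S,3S)-3-acetoxy-2-hydroxy-2-methylbutanoic acid | OC(=O)[C@@](C)(O)[C@H](C)OC(C)=O | intermediate
7 | methyl (5S,6R)-5-(AHMB-oxy)-6-hydroxycyclohexa-1,3-diene-1-carboxylate | C1=C(C(=O)OC)[C@@H](O)[C@@H](OC(=O)[C@@](C)(O)[C@H](C)OC(C)=O)C=C1 | intermediate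
8 | methyl (5S,6R)-5-(AHMB-oxy)-6-(isobutyryloxy)cyclohexa-1,3-diene-1-carboxylate | C1=C(C(=O)OC)[C@@H](OC(=O)C(C)C)[C@@H](OC(=O)[C@@](C)(O)[C@H](C)OC(C)=O)C=C1 | intermediate
9 | methyl (2E)-2-[(1R,2R)-2-(AHMB-oxy)-1-(isobutyryloxy)-3-oxopropyl]-4-hydroperoxy-4-methoxybut-2-enoate (C4 epimers) | COC(OO)/C=C(/C(=O)OC)[C@@H](OC(=O)C(C)C)[C@@H](OC(=O)[C@@](C)(O)[C@H](C)OC(C)=O)C=O | intermediate (not isolated)
10 | methyl (2E)-2-[(1R,2R)-2-(AHMB-oxy)-1-(isobutyryloxy)-3,3-dimethoxypropyl]-4-hydroperoxy-4-methoxybut-2-enoate (C4 epimers) | COC(OO)/C=C(/C(=O)OC)[C@@H](OC(=O)C(C)C)[C@@H](OC(=O)[C@@](C)(O)[C@H](C)OC(C)=O)C(OC)OC | intermediate (not isolated)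
11 | methyl (2E)-2-[(1R,2R)-2-(AHMB-oxy)-1-(isobutyryloxy)-3,3-dimethoxypropyl]-4-oxobut-2-enoate | O=C/C=C(/C(=O)OC)[C@@H](OC(=O)C(C)C)[C@@H](OC(=O)[C@@](C)(O)[C@H](C)OC(C)=O)C(OC)OC | intermediate
12 | methyl (2E)-2-[(1R,2R)-2-(AHMB-oxy)-1-(isobutyryloxy)-3,3-dimethoxypropyl]penta-2,4-dienoate | C=C/C=C(/C(=O)OC)[C@@H](OC(=O)C(C)C)[C@@H](OC(=O)[C@@](C)(O)[C@H](C)OC(C)=O)C(OC)OC | intermediate
13 | but-2-yn-1-ol | CC#CCO | starting material
14 | sodium 2,2-bis(2-methoxyethoxy)-3-methyl-2,5-dihydro-1,2-oxaaluminol-2-uide (cyclic alkenylaluminate) | [Na+].CC1=CCO[Al-]1(OCCOC)OCCOC | intermediate (not isolated)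
15 | (Z)-3-iodobut-2-en-1-ol | OC/C=C(/C)I | intermediate
16 | methyl (2E)-5-(9-borabicyclo[3.3.1]nonan-9-yl)-2-[(1R,2R)-2-(AHMB-oxy)-1-(isobutyryloxy)-3,3-dimethoxypropyl]pent-2-enoate | C1CCC2CCCC1B2CC/C=C(/C(=O)OC)[C@@H](OC(=O)C(C)C)[C@@H](OC(=O)[C@@](C)(O)[C@H](C)OC(C)=O)C(OC)OC | intermediate (not isolated)
17 | methyl (2E,6Z)-2-[(1R,2R)-2-(AHMB-oxy)-1-(isobutyryloxy)-3,3-dimethoxypropyl]-8-hydroxy-6-methylocta-2,6-dienoate | OC/C=C(/C)CC/C=C(/C(=O)OC)[C@@H](OC(=O)C(C)C)[C@@H](OC(=O)[C@@](C)(O)[C@H](C)OC(C)=O)C(OC)OC | intermediate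
18 | methyl (2E,6Z)-2-[(1R,2R)-2-(AHMB-oxy)-1-(isobutyryloxy)-3,3-dimethoxypropyl]-6-methyl-8-oxoocta-2,6-dienoate | O=C/C=C(/C)CC/C=C(/C(=O)OC)[C@@H](OC(=O)C(C)C)[C@@H](OC(=O)[C@@](C)(O)[C@H](C)OC(C)=O)C(OC)OC | intermediate
19 | methyl (2E,6Z)-2-[(1R,2R)-2-(AHMB-oxy)-1-(isobutyryloxy)-3-oxopropyl]-6-methyl-8-oxoocta-2,6-dienoate | O=C/C=C(/C)CC/C=C(/C(=O)OC)[C@@H](OC(=O)C(C)C)[C@@H](OC(=O)[C@@](C)(O)[C@H](C)OC(C)=O)C=O | intermediate
20 | methyl (2E,6Z)-2-[(1R,2S,3RS)-2-(AHMB-oxy)-3-hydroxy-1-(isobutyryloxy)-4-(methoxycarbonyl)pent-4-en-1-yl]-6-methyl-8-oxoocta-2,6-dienoate | O=C/C=C(/C)CC/C=C(/C(=O)OC)[C@@H](OC(=O)C(C)C)[C@@H](OC(=O)[C@@](C)(O)[C@H](C)OC(C)=O)C(O)C(=C)C(=O)OC | intermediate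
21 | methyl (2E,6Z)-2-[(1R,2S,3Z)-2-(AHMB-oxy)-4-(bromomethyl)-1-(isobutyryloxy)-5-methoxy-5-oxopent-3-en-1-yl]-6-methyl-8-oxoocta-2,6-dienoate | O=C/C=C(/C)CC/C=C(/C(=O)OC)[C@@H](OC(=O)C(C)C)[C@@H](OC(=O)[C@@](C)(O)[C@H](C)OC(C)=O)/C=C(/C(=O)OC)CBr | intermediate
22 | methyl (1E,5Z,7R,8S,9S,10R)-9-(AHMB-oxy)-7-hydroxy-10-(isobutyryloxy)-8-(3-methoxy-3-oxoprop-1-en-2-yl)-5-methylcyclodeca-1,5-diene-1-carboxylate | COC(=O)C(=C)[C@H]1[C@H](O)/C=C(/C)CC/C=C(/C(=O)OC)[C@@H](OC(=O)C(C)C)[C@H]1OC(=O)[C@@](C)(O)[C@H](C)OC(C)=O | intermediate (not isolated)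
23 | CNP0479879.1, methyl (3aS,4S,5R,6E,10Z,11aR)-4-(AHMB-oxy)-5-(isobutyryloxy)-10-methyl-3-methylidene-2-oxo-2,3,3a,4,5,8,9,11a-octahydrocyclodeca[b]furan-6-carboxylate | C=C1C(=O)O[C@@H]2/C=C(/C)CC/C=C(/C(=O)OC)[C@@H](OC(=O)C(C)C)[C@@H](OC(=O)[C@@](C)(O)[C@H](C)OC(C)=O)[C@@H]12 | target

**Step count and risks**
Total steps: 15. Longest linear sequence: 13 steps (steps 2, 3, 4, 5, 6, 7, 8, 10, 11, 12, 13, 14, 15, from tiglyl alcohol 3); 11 steps from methyl benzoate 1.

The three steps most likely to fail: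

Step 7. The ozonolysis relies on the direction of Criegee fragmentation to tell C7 from C2; if that direction is poor, the wrong terminus is acetalised. Fallback, from 8 back to 11: cleave in two stages and differentiate by chemoselectivity. OsO4 (cat.) with N-methylmorpholine N-oxide dihydroxylates only the electron-richer distal alkene, anti to the two acyloxy groups, to give the ring 3,4-diol F1. NaIO4 cleaves it to the dialdehyde F2. CeCl3·7H2O with HC(OMe)3 in MeOH then acetalises only the non-conjugated α-acyloxy aldehyde and delivers 11.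

Step 12. Unmasking an α-acyloxy dimethyl acetal needs strong aqueous acid, which may isomerise the Z-enal or cost the C8 ester. Fallback, from 8 back to 19: carry C7 at the alcohol level and unmask by oxidation. Ozonolysis of 8 in CH2Cl2/MeOH with NaBH4/CeCl3·7H2O work-up gives the seco diol F3. MnO2 oxidises only the allylic alcohol to the hydroxy enal F4. Wittig methylenation gives the hydroxy diene F5. Hydroboration with 9-BBN gives the alkylborane F6, which is coupled with 15 as in step 10 to the bis-primary diol F7. Dess–Martin periodinane oxidises both primary alcohols at once and gives 19. The step count is unchanged; the price is a free C7 hydroxyl next to the C8 ester (acyl migration risk) in the basic steps.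

Step 15. The closure may give the wrong C6/C7 diastereomer (the acyclic preference of such allylmetals is the cis-lactone), or the allylchromium may expel the C8 carboxylate by 1,4-elimination. Fallback, from 19 back to 22 and 23: replace the allylmetal (closed transition state) by an allylsilane (open transition state, no organometallic). Wittig reaction of the C7 aldehyde of 19 with the stabilised silyl ylide F8 gives the 2-(trimethylsilylmethyl)enoate allylsilane F9. BF3·OEt2 in CH2Cl2 at −78 °C then effects an intramolecular Hosomi–Sakurai allylation of the enal (C7 onto C6) to give 22, which lactonises with PPTS to 23.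

Further compounds
F1 | step 7 | methyl (3R,4R,5S,6R)-5-(AHMB-oxy)-3,4-dihydroxy-6-(isobutyryloxy)cyclohex-1-ene-1-carboxylate | C1=C(C(=O)OC)[C@@H](OC(=O)C(C)C)[C@@H](OC(=O)[C@@](C)(O)[C@H](C)OC(C)=O)[C@H](O)[C@@H]1O
F2 | step 7 | methyl (2E)-2-[(1R,2R)-2-(AHMB-oxy)-1-(isobutyryloxy)-3-oxopropyl]-4-oxobut-2-enoate | O=C/C=C(/C(=O)OC)[C@@H](OC(=O)C(C)C)[C@@H](OC(=O)[C@@](C)(O)[C@H](C)OC(C)=O)C=O
F3 | step 12 | methyl (2E)-2-[(1R,2S)-2-(AHMB-oxy)-3-hydroxy-1-(isobutyryloxy)propyl]-4-hydroxybut-2-enoate | OC/C=C(/C(=O)OC)[C@@H](OC(=O)C(C)C)[C@@H](OC(=O)[C@@](C)(O)[C@H](C)OC(C)=O)CO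
F4 | step 12 | methyl (2E)-2-[(1R,2S)-2-(AHMB-oxy)-3-hydroxy-1-(isobutyryloxy)propyl]-4-oxobut-2-enoate | O=C/C=C(/C(=O)OC)[C@@H](OC(=O)C(C)C)[C@@H](OC(=O)[C@@](C)(O)[C@H](C)OC(C)=O)CO
F5 | step 12 | methyl (2E)-2-[(1R,2S)-2-(AHMB-oxy)-3-hydroxy-1-(isobutyryloxy)propyl]penta-2,4-dienoate | C=C/C=C(/C(=O)OC)[C@@H](OC(=O)C(C)C)[C@@H](OC(=O)[C@@](C)(O)[C@H](C)OC(C)=O)CO
F6 | step 12 | methyl (2E)-5-(9-borabicyclo[3.3.1]nonan-9-yl)-2-[(1R,2S)-2-(AHMB-oxy)-3-hydroxy-1-(isobutyryloxy)propyl]pent-2-enoate | C1CCC2CCCC1B2CC/C=C(/C(=O)OC)[C@@H](OC(=O)C(C)C)[C@@H](OC(=O)[C@@](C)(O)[C@H](C)OC(C)=O)CO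
F7 | step 12 | methyl (2E,6Z)-2-[(1R,2S)-2-(AHMB-oxy)-3-hydroxy-1-(isobutyryloxy)propyl]-8-hydroxy-6-methylocta-2,6-dienoate | OC/C=C(/C)CC/C=C(/C(=O)OC)[C@@H](OC(=O)C(C)C)[C@@H](OC(=O)[C@@](C)(O)[C@H](C)OC(C)=O)CO
F8 | step 15 | methyl 3-(trimethylsilyl)-2-(triphenylphosphoranylidene)propanoate | COC(=O)C(C[Si](C)(C)C)=P(c1ccccc1)(c1ccccc1)c1ccccc1
F9 | step 15 | methyl (2E,6Z)-2-[(1R,2S,3Z)-2-(AHMB-oxy)-1-(isobutyryloxy)-5-methoxy-5-oxo-4-[(trimethylsilyl)methyl]pent-3-en-1-yl]-6-methyl-8-oxoocta-2,6-dienoate | O=C/C=C(/C)CC/C=C(/C(=O)OC)[C@@H](OC(=O)C(C)C)[C@@H](OC(=O)[C@@](C)(O)[C@H](C)OC(C)=O)/C=C(/C(=O)OC)C[Si](C)(C)C
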